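**Plan**
- Retrosynthesis: the (1E)-disubstituted alkene of the heptadienyl chain is cut first (cross-metathesis), giving an eastern vinyl-oxolane lactone and a western skipped-dienyl butenolide. The saturated lactone is then cut at C2–C3 (and C2–O1) back to a tertiary vinyl carbinol plus CO.
- Enabling feature: lactone C5 is a fully substituted carbinol carbon, so O1–C5–C4–C3 is a tertiary allylic alcohol in disguise (O–C–CH=CH2). It lacks only the carbonyl carbon C2, so the oxolan-2-one ring can close by a formal (4+1) carbonylation.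
- Forward, east: (R)-linalool → (E)-allylic alcohol → Sharpless epoxidation and 5-exo epoxide opening (oxolane ring) → terminal epoxide → vinyl carbinol → Pd-catalysed cyclocarbonylation (lactone ring).
- Forward, west: α-phenylsulfanyl lactone alkylation and sulfoxide elimination (butenolide ring), (E)-selective allylic oxidation, bromide, vinyl Stille coupling; the halves are then joined by cross-metathesis.
- Stereochemistry: the quaternary oxolane carbon comes from (R)-linalool. The oxolane CH and the lactone quaternary carbon come from the L-(+)-tartrate epoxidation (inversion at CH on ring closure, retention at the carbinol). Both E alkenes come from the SeO2 rule and from thermodynamic control in metathesis.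

Key step: step 5

Remark: commercial (R)-(−)-linalool is taken as enantiomerically pure; 10, 11, 14 and 15 are racemic, which is of no consequence because that stereocentre is removed in step 8.

**Step 1**
Reactants: 1 (R)-(−)-linalool [(3R)-3,7-dimethylocta-1,6-dien-3-ol]
Product: 2 (2E,6R)-2,6-dimethylocta-2,7-diene-1,6-diol
Conditions: SeO2 (0.3 equiv), t-BuOOH (2.5 equiv), salicylic acid (0.1 equiv), CH2Cl2, 0 °C to rt
Reagents that add atoms: tert-butyl hydroperoxide, CC(C)(C)OO
Why: Sharpless–Umbreit allylic oxidation (ene reaction, then [2,3]-shift of the allylseleninic acid) takes place at the electron-rich trisubstituted alkene and, by the usual rule, at its (E)-methyl group, so the (E)-allylic alcohol should form while the vinyl carbinol end is left alone.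

**Step 2**
Reactants: 2 (2E,6R)-2,6-dimethylocta-2,7-diene-1,6-diol
Product: 4 (2S)-2-[(2R,5R)-5-ethenyl-5-methyloxolan-2-yl]propane-1,2-diol, via epoxy diol 3 (not isolated)
Conditions: Ti(OiPr)4 (10 mol %), L-(+)-diethyl tartrate (12 mol %), t-BuOOH (1.5 equiv), 4 Å MS, CH2Cl2, −20 °C; aqueous tartaric acid work-up, then crude with CSA (10 mol %), CH2Cl2, 0 °C to rt
Reagents that add atoms: tert-butyl hydroperoxide, CC(C)(C)OO
Why: Sharpless asymmetric epoxidation with L-(+)-tartrate should give the (2S,3S)-epoxide under reagent control (the tertiary vinyl carbinol is not a competent substrate), and the tertiary hydroxyl then opens it 5-exo-tet at the secondary carbon with inversion, which sets the oxolane CH as R and leaves the new tertiary carbinol as S, the hydroxymethyl group disfavouring 6-endo opening at the quaternary carbon.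

**Step 3**
Reactants: 4 (2S)-2-[(2R,5R)-5-ethenyl-5-methyloxolan-2-yl]propane-1,2-diol
Product: 6 (2R,5R)-2-ethenyl-2-methyl-5-[(2S)-2-methyloxiran-2-yl]oxolane, via primary tosylate 5 (not isolated)
Conditions: NaH (2.2 equiv), 1-(p-toluenesulfonyl)imidazole (1.05 equiv), THF, 0 °C to rt
Reagents that add atoms: none
Why: Selective sulfonylation of the primary alkoxide followed by intramolecular Williamson closure by the tertiary alkoxide (one-pot diol-to-epoxide conversion) leaves the C–O bond of the carbinol centre untouched, so its configuration is retained.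

**Step 4**
Reactants: 6 (2R,5R)-2-ethenyl-2-methyl-5-[(2S)-2-methyloxiran-2-yl]oxolane
Product: 8 (2S)-2-[(2R,5R)-5-ethenyl-5-methyloxolan-2-yl]but-3-en-2-ol, via oxido sulfonium betaine 7 (not isolated)
Conditions: Me3S+ I− (4 equiv), n-BuLi (3.9 equiv), THF, −10 °C to rt
Reagents that add atoms: trimethylsulfonium iodide, C[S+](C)C.[I-]
Why: Dimethylsulfonium methylide opens the epoxide at its CH2 terminus (SN2) and a second equivalent converts the oxido sulfonium salt into its ylide, which eliminates dimethyl sulfide to give the one-carbon-homologated tertiary allylic alcohol (epoxide-to-allylic-alcohol homologation) without touching the stereocentre.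

**Step 5**
Reactants: 8 (2S)-2-[(2R,5R)-5-ethenyl-5-methyloxolan-2-yl]but-3-en-2-ol
Product: 9 (5S)-5-[(2R,5R)-5-ethenyl-5-methyloxolan-2-yl]-5-methyloxolan-2-one
Conditions: Pd(dba)2 (4 mol %), dppb (4 mol %), CO (40 atm), H2 (14 atm), CH2Cl2, 110 °C
Reagents that add atoms: carbon monoxide, [C-]#[O+]
Why: Zerovalent palladium and H2 give a hydridopalladium species that adds across the carbinol vinyl group with palladium on the terminal CH2 (the fully substituted carbinol carbon blocks the branched mode); CO then inserts into this primary alkyl–Pd bond, which is the event that makes the CH2–C(=O) bond, and the tertiary hydroxyl four atoms away takes up the acyl–Pd to release the lactone and return the hydride. The closest known reaction type is the palladium/dppb-catalysed cyclocarbonylation of tertiary allylic alcohols to γ-butyrolactones under CO/H2, of which this is a direct application. The one ring formed, the oxolan-2-one, closes in a formal (4+1) sense from the O–C–C=C unit and CO, the final acyl capture being 5-exo-trig. No stereocentre is created, and the carbinol centre keeps its S configuration because none of its four bonds is broken. The step needs chemoselectivity between the two vinyl groups and regioselectivity for the linear acyl: only the carbinol vinyl has a hydroxyl placed to trap the acyl–Pd, whereas hydropalladation and CO insertion at the ether-bound vinyl are reversible and unproductive without a nucleophile, and neither vinyl carries an allylic hydrogen, so double-bond migration cannot occur.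

**Step 6**
Reactants: 10 3-bromooxolan-2-one (racemic α-bromo-γ-butyrolactone)
Product: 11 3-(phenylsulfanyl)oxolan-2-one
Conditions: PhSH (1.05 equiv), K2CO3 (1.1 equiv), acetone, 0 °C to rt
Reagents that add atoms: benzenethiol, Sc1ccccc1
Why: SN2 displacement of the activated α-bromide by thiolate should be fast and clean, and the new stereocentre is formed as a racemate that is removed later.

**Step 7**
Reactants: 11 3-(phenylsulfanyl)oxolan-2-one; 12 5-bromo-2-methylpent-2-ene
Product: 14 3-(4-methylpent-3-en-1-yl)-3-(phenylsulfanyl)oxolan-2-one, via lithium enolate 13 (not isolated)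
Conditions: LiN(SiMe3)2 (1.05 equiv), THF, −78 °C; then 12 (1.2 equiv), HMPA, −78 °C to rt
Reagents that add atoms: none
Why: Alkylation of the sulfur-stabilised lactone enolate with a primary bromide is the standard entry to α-alkyl-α-phenylsulfanyl lactones, the quaternary centre being formed as a racemate that step 8 destroys.

**Step 8**
Reactants: 14 3-(4-methylpent-3-en-1-yl)-3-(phenylsulfanyl)oxolan-2-one
Product: 16 3-(4-methylpent-3-en-1-yl)furan-2(5H)-one, via sulfoxide 15 (not isolated)
Conditions: mCPBA (1.0 equiv), CH2Cl2, −78 °C; NaHCO3 wash, then toluene, 110 °C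
Reagents that add atoms: none
Why: Chemoselective S-oxidation at low temperature (the sulfide is far more nucleophilic than the trisubstituted alkene) followed by thermal syn-elimination of benzenesulfenic acid, which in α-sulfinyl lactones favours the endocyclic alkene, should give the α-substituted butenolide.

**Step 9**
Reactants: 16 3-(4-methylpent-3-en-1-yl)furan-2(5H)-one
Product: 17 3-[(3E)-5-hydroxy-4-methylpent-3-en-1-yl]furan-2(5H)-one
Conditions: SeO2 (0.3 equiv), t-BuOOH (2.5 equiv), salicylic acid (0.1 equiv), CH2Cl2, rt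
Reagents that add atoms: tert-butyl hydroperoxide, CC(C)(C)OO
Why: SeO2/t-BuOOH allylic oxidation is selective for the (E)-methyl group of the electron-rich trisubstituted alkene, the electron-poor butenolide alkene being inert, so the (E)-2-methylallylic alcohol is expected.

**Step 10**
Reactants: 17 3-[(3E)-5-hydroxy-4-methylpent-3-en-1-yl]furan-2(5H)-one
Product: 18 3-[(3E)-5-bromo-4-methylpent-3-en-1-yl]furan-2(5H)-one
Conditions: CBr4 (1.2 equiv), PPh3 (1.25 equiv), CH2Cl2, 0 °C
Reagents that add atoms: carbon tetrabromide, BrC(Br)(Br)Br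
Why: Appel bromination converts the primary allylic alcohol under neutral conditions, without allylic transposition or change of alkene geometry and without harm to the butenolide.

**Step 11**
Reactants: 18 3-[(3E)-5-bromo-4-methylpent-3-en-1-yl]furan-2(5H)-one
Product: 19 3-[(3E)-4-methylhepta-3,6-dien-1-yl]furan-2(5H)-one
Conditions: tributyl(vinyl)stannane (1.2 equiv), Pd2(dba)3 (2.5 mol %), AsPh3 (10 mol %), THF, 50 °C
Reagents that add atoms: tributyl(ethenyl)stannane, C=C[Sn](CCCC)(CCCC)CCCC
Why: Stille coupling of an allylic bromide with a vinylstannane proceeds through a π-allylpalladium intermediate that couples at its less hindered CH2 terminus and keeps the favoured syn (E) geometry, which should give the skipped diene under neutral conditions.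

**Step 12**
Reactants: 9 (5S)-5-[(2R,5R)-5-ethenyl-5-methyloxolan-2-yl]-5-methyloxolan-2-one; 19 3-[(3E)-4-methylhepta-3,6-dien-1-yl]furan-2(5H)-one
Product: 20 (5S)-5-methyl-5-[(2R,5R)-5-methyl-5-[(1E,4E)-4-methyl-7-(2-oxo-2,5-dihydrofuran-3-yl)hepta-1,4-dien-1-yl]oxolan-2-yl]oxolan-2-one
Conditions: second-generation Hoveyda–Grubbs catalyst RuCl2(H2IMes)(=CH-C6H4-2-OiPr) (10 mol %), 19 (3 equiv), 1,4-benzoquinone (10 mol %), CH2Cl2, 40 °C
Reagents that add atoms: none
Why: Selective olefin cross-metathesis between an unhindered terminal alkene (used in excess, its homodimer re-entering the cycle) and a vinyl group on a fully substituted carbon (which cannot homodimerise) should give the hindered 1,2-disubstituted alkene as the E isomer under thermodynamic control, the trisubstituted and butenolide alkenes not being engaged.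

**Compound list**
1 | (R)-(−)-linalool, (3R)-3,7-dimethylocta-1,6-dien-3-ol | C=C[C@](C)(O)CCC=C(C)C | starting material
2 | (2E,6R)-2,6-dimethylocta-2,7-diene-1,6-diol | C=C[C@](C)(O)CC/C=C(\C)CO | intermediate
3 | [(2S,3S)-3-[(3R)-3-hydroxy-3-methylpent-4-en-1-yl]-2-methyloxiran-2-yl]methanol | C=C[C@](C)(O)CC[C@@H]1O[C@@]1(C)CO | intermediate
4 | (2S)-2-[(2R,5R)-5-ethenyl-5-methyloxolan-2-yl]propane-1,2-diol | C=C[C@@]1(C)CC[C@H]([C@@](C)(O)CO)O1 | intermediate
5 | (2S)-2-[(2R,5R)-5-ethenyl-5-methyloxolan-2-yl]-2-hydroxypropyl 4-methylbenzenesulfonate | C=C[C@@]1(C)CC[C@H]([C@@](C)(O)COS(=O)(=O)c2ccc(C)cc2)O1 | intermediate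
6 | (2R,5R)-2-ethenyl-2-methyl-5-[(2S)-2-methyloxiran-2-yl]oxolane | C=C[C@@]1(C)CC[C@H]([C@]2(C)CO2)O1 | intermediate
7 | (2S)-4-(dimethylsulfaniumyl)-2-[(2R,5R)-5-ethenyl-5-methyloxolan-2-yl]butan-2-olate | C=C[C@@]1(C)CC[C@H]([C@@](C)([O-])CC[S+](C)C)O1 | intermediate
8 | (2S)-2-[(2R,5R)-5-ethenyl-5-methyloxolan-2-yl]but-3-en-2-ol | C=C[C@@]1(C)CC[C@H]([C@@](C)(O)C=C)O1 | intermediate
9 | (5S)-5-[(2R,5R)-5-ethenyl-5-methyloxolan-2-yl]-5-methyloxolan-2-one | C=C[C@@]1(C)CC[C@H]([C@]2(C)CCC(=O)O2)O1 | intermediate
10 | 3-bromooxolan-2-one (racemic) | O=C1OCCC1Br | starting material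
11 | 3-(phenylsulfanyl)oxolan-2-one (racemic) | O=C1OCCC1Sc1ccccc1 | intermediate
12 | 5-bromo-2-methylpent-2-ene | CC(C)=CCCBr | starting material
13 | lithium 3-(phenylsulfanyl)-4,5-dihydrofuran-2-olate | [Li+].[O-]C1=C(Sc2ccccc2)CCO1 | intermediate
14 | 3-(4-methylpent-3-en-1-yl)-3-(phenylsulfanyl)oxolan-2-one (racemic) | CC(C)=CCCC1(Sc2ccccc2)CCOC1=O | intermediate
15 | 3-(benzenesulfinyl)-3-(4-methylpent-3-en-1-yl)oxolan-2-one (racemic) | CC(C)=CCCC1(S(=O)c2ccccc2)CCOC1=O | intermediate
16 | 3-(4-methylpent-3-en-1-yl)furan-2(5H)-one | CC(C)=CCCC1=CCOC1=O | intermediate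
17 | 3-[(3E)-5-hydroxy-4-methylpent-3-en-1-yl]furan-2(5H)-one | C/C(CO)=C\CCC1=CCOC1=O | intermediate
18 | 3-[(3E)-5-bromo-4-methylpent-3-en-1-yl]furan-2(5H)-one | C/C(CBr)=C\CCC1=CCOC1=O | intermediate
19 | 3-[(3E)-4-methylhepta-3,6-dien-1-yl]furan-2(5H)-one | C/C(CC=C)=C\CCC1=CCOC1=O | intermediate
20 | (5S)-5-methyl-5-[(2R,5R)-5-methyl-5-[(1E,4E)-4-methyl-7-(2-oxo-2,5-dihydrofuran-3-yl)hepta-1,4-dien-1-yl]oxolan-2-yl]oxolan-2-one | C/C(=C\CCC1=CCOC1=O)C/C=C/[C@@]1(C)CC[C@H]([C@]2(C)CCC(=O)O2)O1 | target

**Step count and risks**
Total: 12 steps. Longest linear sequence: 7 steps (steps 6 to 12); the eastern line is 6 steps (steps 1 to 5 and 12).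

Steps most likely to fail:

1. Step 5. What may go wrong: loss of chemoselectivity (carbonylation or reduction at the ether-bound vinyl group), or palladium-induced ionisation of the tertiary allylic C–O bonds under the hot CO/H2 conditions. The fallback sets out from epoxide 6 and comes back at lactone 9. Epoxide 6 would be opened at its CH2 terminus with dilithioacetate (AcOH, 2 LiN(iPr)2, THF/HMPA, 45 °C) to give (4S)-4-[(2R,5R)-5-ethenyl-5-methyloxolan-2-yl]-4-hydroxypentanoic acid F1, which would lactonise on acidification (TsOH, toluene, rt) to 9. This builds the lactone by enolate alkylation and O-acylation, with no CO, H2 or palladium present.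

2. Step 12. What may go wrong: the hindered vinyl group on the quaternary oxolane carbon fails to enter the metathesis cycle, so that only homodimerisation of 19 occurs, or the double bond of the skipped diene migrates. The fallback sets out from 9, uses bromide 18, and comes back at 20. Ozonolysis of 9 (O3, CH2Cl2, −78 °C; PPh3) would give (2R,5R)-2-methyl-5-[(2S)-2-methyl-5-oxooxolan-2-yl]oxolane-2-carbaldehyde F2. Ohira–Bestmann homologation (dimethyl (1-diazo-2-oxopropyl)phosphonate, K2CO3, MeOH) would give (5S)-5-[(2R,5R)-5-ethynyl-5-methyloxolan-2-yl]-5-methyloxolan-2-one F3. Palladium-catalysed hydrostannylation (Bu3SnH, PdCl2(PPh3)2, THF, 0 °C) would give (5S)-5-methyl-5-[(2R,5R)-5-methyl-5-[(E)-2-(tributylstannyl)ethenyl]oxolan-2-yl]oxolan-2-one F4. Stille coupling of F4 with allylic bromide 18 (Pd2(dba)3, AsPh3, THF, 50 °C) would then form the allyl–vinyl single bond of the skipped diene and give 20 directly.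

3. Step 4. What may go wrong: slow attack of the ylide at the neopentyl-type epoxide carbon, with base-induced rearrangement of the epoxide taking over. The fallback sets out from diol 4 and comes back at 8. Parikh–Doering oxidation of the primary alcohol of 4 (SO3·pyridine, DMSO, iPr2NEt, CH2Cl2, 0 °C) would give (2R)-2-[(2R,5R)-5-ethenyl-5-methyloxolan-2-yl]-2-hydroxypropanal F5. Wittig methylenation with excess ylide (Ph3PCH3Br, KN(SiMe3)2, THF, −78 to 0 °C) would give 8.

**Further compounds**
F1 | step 5 | (4S)-4-[(2R,5R)-5-ethenyl-5-methyloxolan-2-yl]-4-hydroxypentanoic acid | C=C[C@@]1(C)CC[C@H]([C@@](C)(O)CCC(=O)O)O1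
F2 | step 12 | (2R,5R)-2-methyl-5-[(2S)-2-methyl-5-oxooxolan-2-yl]oxolane-2-carbaldehyde | O=C[C@@]1(C)CC[C@H]([C@]2(C)CCC(=O)O2)O1
F3 | step 12 | (5S)-5-[(2R,5R)-5-ethynyl-5-methyloxolan-2-yl]-5-methyloxolan-2-one | C#C[C@@]1(C)CC[C@H]([C@]2(C)CCC(=O)O2)O1
F4 | step 12 | (5S)-5-methyl-5-[(2R,5R)-5-methyl-5-[(E)-2-(tributylstannyl)ethenyl]oxolan-2-yl]oxolan-2-one | CCCC[Sn](CCCC)(CCCC)/C=C/[C@@]1(C)CC[C@H]([C@]2(C)CCC(=O)O2)O1
F5 | step 4 | (2R)-2-[(2R,5R)-5-ethenyl-5-methyloxolan-2-yl]-2-hydroxypropanal | C=C[C@@]1(C)CC[C@H]([C@@](C)(O)C=O)O1
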